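If a carrier shuttles between two states, the first question is what share of it is working, and two chemists disputed exactly that for this flask.

starting material 37 mM; salt in the second phase 37.0 mM; capture agent 1.85 mM; spent carrier 7.0 mM; time 2.5 d; volume of the second phase over the first 1.0

- amount of target and crystals together at 2.5 d, in percent of the starting material charged
- the change that raises the amount of target and crystals together at 2.5 d, in percent of the starting material charged most ("none" if none brings more than 2 percentage points) (south-east / north-east / south-west / none)
- amount of target and crystals together at 2.5 d, in percent of the starting material charged, after north-east

- target is meant together with its crystals
- in the second phase: salt in the second phase, spent salt in the second phase; everything else is in the first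
- charges count per volume of the first phase; a concentration in a rate is the amount of a species over the volume of its own phase; every rate counts per litre of the first phase
- solid, in amounts per volume of the solution: crystals
- run time (flask): 2.5 d

- south-east: doubling the solubility in step 2, all else as stated
- north-east: doubling the dissolution coefficient of step 2, all else as stated
- south-west: doubling the amount of salt in the second phase, all else as stated

    target + fresh carrier ⇌ isomer of the product + fresh carrier, rate k1*[target]*[fresh carrier] forward; the back reaction follows from the equilibrium constant (K1 = 0.363, k1 = 2.97 × 10⁻⁴ /M/s)
    crystals ⇌ target, rate k2*(cs2 - [target]) while solid is left; crystals form when [target] > cs2 (cs2 = 18 mM, k2 = 8.22 × 10⁻⁴ /s)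
    spent carrier + salt in the second phase ⇌ fresh carrier + spent salt in the second phase (K3 = 0.33, k3 = 0.00179 /M/s)
    spent carrier + capture agent → trapped intermediate (k4 = 0.00485 /M/s)
    starting material + fresh carrier → target + spent carrier (k5 = 7.09 × 10⁻⁴ /M/s)

Fresh carrier turns starting material into target and becomes spent carrier. Salt in the second phase refills it, giving spent salt, and that refill also runs back. Capture agent traps spent carrier.

Both chemists subtract the capture agent, which leaves 5.15 mM of carrier in the round. Counted as fresh throughout, that carrier gives starting material a pseudo-first-order exponent of 0.789 over 2.5 d.

Set spending of fresh carrier equal to refilling, a quasi-steady state. The carrier concentration then drops out of the quotient of the two rates, and spent over fresh carrier is starting material per salt times the spending ratio: the rate constant of spending over that of refilling, 0.396.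

The first chemist stops there. With equal charges his fresh share is 0.716, which turns over 43.2%.

The second objects that the refill runs back. Her fresh share, of fresh plus spent, is one over the sum of one, the spending ratio times starting material per salt, and spent salt per salt divided by 0.33.

I side with her and commit to a number. Take mid-run at a quarter of the charge turned over, so spent salt is a third of salt. The share is then 0.416, and the yield 27.9%.

Crystals need 0.486 of the charge in solution, more than that, so I put north-east at 27.9%. Doubled salt, with the same quarter of the charge turned over, lifts the mid-run share to 0.624, so my choice is south-west.

The forecast takes her side with a slightly different number: 28.5%, between 24% and 33%, with north-east at 28.5% and south-west as the choice. Its grounds are a refill “held back by the build-up of spent salt”.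

The simulation gives 28.2%, north-east 28.2%, and south-west with a gain of 7.8 percentage points. His number falls. His share is her rule with spent salt per salt taken as nothing, so it holds where that quotient is small against 0.33. In the flask at 0.250 d the quotient already read 0.143.

In the flask at 2.50 d, fresh carrier was made at 0.889 of the rate at which it was used, close to balance. The spending ratio with the end readings of salt and starting material gives a fresh share of 0.328, and the carrier readings give 0.333. In the neighbour flask with 22 mM of starting material, the same ratio with its end readings gives 0.429. That flask's carrier readings give 0.435, and its yield reads 32.4%.

The constants used here were chosen freely; the run is a simulation.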